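##Retrosynthetic overview

1. Target 17 ⇐ 15: two singlet-oxygen ene reactions on the skipped-diene side chain, then Kornblum–DeLaMare dehydration of the secondary hydroperoxide only.
2. 15 ⇐ 14 ⇐ 13: the cyclohexane closes last, by an intramolecular carbonyl-ene reaction of an acyclic farnesane-type epoxy ketoaldehyde. Electrophilic C-1 attacks the 6,7-olefin and a proton is lost to the carbonyl oxygen, as in farnesyl → bisabolyl → bisabolene; this sets the carbinol and side-chain stereocentres.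
3. 13 ⇐ 12 ⇐ 10 ⇐ 8: the epoxide ring is made first, by Sharpless epoxidation of the Z-trisubstituted olefin of allylic alcohol 7; it is the only source of absolute configuration.
4. 7 ⇐ 6 ⇐ 4 + 2: a Z-configured C5 bromo ester (from butenolide 3) is coupled with the E-alkenylalane from alkyne 2 (from bromide 1).
5. Ring order: epoxide (step 5), then cyclohexane (step 8).

Assumption: only substrates, intermediates and products carry numbers; reagents are named in the step lines, and peroxidic material is handled cold and on small scale.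

## Route

Step 1
Reactants: 1 5-bromo-2-methylpent-2-ene
Product: 2 6-methylhept-5-en-1-yne
Conditions: LiC≡CH·H2NCH2CH2NH2, DMSO, 10 °C → rt
Reagents that add atoms: lithium acetylide ethylenediamine complex, [Li+].[C-]#C.NCCN
Why: SN2 alkylation of acetylide by the primary homoallylic bromide; no stereocentre is formed.

Step 2
Reactants: 3 3-methylfuran-2(5H)-one
Product: 4 methyl (2Z)-4-bromo-2-methylbut-2-enoate
Conditions: HBr (3 M in MeOH), 0 °C → rt
Reagents that add atoms: hydrogen bromide, Br; methanol, CO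
Why: acid-promoted SN2 opening of the allylic lactone C–O bond by bromide with Fischer esterification; the Z geometry is inherited from the ring.

Step 3
Reactants: 2 6-methylhept-5-en-1-yne; 4 methyl (2Z)-4-bromo-2-methylbut-2-enoate
Product: 6 methyl (2Z,5E)-2,6,10-trimethylundeca-2,5,9-trienoate, via alkenylalane 5 (not isolated)
Conditions: Me3Al (2 equiv), Cp2ZrCl2 (20 mol %), CH2Cl2, rt; then 4, Pd(PPh3)4 (5 mol %), THF, 0 °C → rt
Reagents that add atoms: trimethylaluminium, C[Al](C)C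
Why: Negishi zirconium-catalysed syn-carboalumination fixes the E-alkenylalane, and zerovalent-palladium allyl–alkenyl cross-coupling at the CH2 terminus joins the fragments with retention of both olefin geometries.

Step 4
Reactants: 6 methyl (2Z,5E)-2,6,10-trimethylundeca-2,5,9-trienoate
Product: 7 (2Z,5E)-2,6,10-trimethylundeca-2,5,9-trien-1-ol
Conditions: i-Bu2AlH (2.2 equiv), CH2Cl2, −78 °C
Reagents that add atoms: none
Why: 1,2-reduction of the conjugated ester by the aluminium hydride at low temperature leaves the Z and E olefins untouched.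

Step 5
Reactants: 7 (2Z,5E)-2,6,10-trimethylundeca-2,5,9-trien-1-ol
Product: 8 [(2R,3S)-3-[(2E)-3,7-dimethylocta-2,6-dien-1-yl]-2-methyloxiran-2-yl]methanol
Conditions: Ti(OiPr)4 (10 mol %), D-(−)-diethyl tartrate (12 mol %), t-BuOOH, 4 Å MS, CH2Cl2, −20 °C
Reagents that add atoms: tert-butyl hydroperoxide, CC(C)(C)OO
Why: Sharpless asymmetric epoxidation; the titanium-bound allylic hydroxyl restricts reaction to the 2,3-olefin, and the D-tartrate delivers oxygen to the face that gives the (2R,3S) cis-epoxide (about 90% ee expected for a Z-2-methyl allylic alcohol), which carries both epoxide stereocentres of the target.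

Step 6
Reactants: 8 [(2R,3S)-3-[(2E)-3,7-dimethylocta-2,6-dien-1-yl]-2-methyloxiran-2-yl]methanol
Product: 10 (2S,3S)-3-[(2E)-3,7-dimethylocta-2,6-dien-1-yl]-2-methyloxirane-2-carboxylic acid, via epoxy aldehyde 9 (not isolated)
Conditions: TEMPO (20 mol %), PhI(OAc)2 (2.2 equiv), MeCN–pH 7 buffer, 0 °C → rt
Reagents that add atoms: water, O
Why: oxoammonium (TEMPO) oxidation takes the primary alcohol through the aldehyde hydrate to the acid under near-neutral conditions that spare the epoxide and both olefins; the stereocentres are not touched.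

Step 7
Reactants: 10 (2S,3S)-3-[(2E)-3,7-dimethylocta-2,6-dien-1-yl]-2-methyloxirane-2-carboxylic acid
Product: 12 2-diazo-1-[(2S,3S)-3-[(2E)-3,7-dimethylocta-2,6-dien-1-yl]-2-methyloxiran-2-yl]ethan-1-one, via mixed anhydride 11 (not isolated)
Conditions: i-BuOCOCl, N-methylmorpholine, THF, −20 °C; then CH2N2, Et2O, −20 → 0 °C
Reagents that add atoms: diazomethane, C=[N+]=[N-]
Why: acylation of diazomethane by the mixed carbonic anhydride (first stage of the Arndt–Eistert sequence) gives the epoxy diazomethyl ketone cold and base-free, so the glycidic unit neither opens nor decarboxylates.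

Step 8
Reactants: 12 2-diazo-1-[(2S,3S)-3-[(2E)-3,7-dimethylocta-2,6-dien-1-yl]-2-methyloxiran-2-yl]ethan-1-one
Product: 14 (1S,3S,4S,6S)-3-hydroxy-1-methyl-4-[(2E)-6-methylhepta-2,5-dien-2-yl]-7-oxabicyclo[4.1.0]heptan-2-one, via epoxy ketoaldehyde 13 (not isolated)
Conditions: dimethyldioxirane (1.0 equiv), acetone, −78 → −20 °C; then Cu(SbF6)2·(S,S)-t-Bu-box (10 mol %; box = 2,2′-(propane-2,2-diyl)bis[(4S)-4-tert-butyl-4,5-dihydrooxazole]), 4 Å MS, CH2Cl2, −40 → 0 °C
Reagents that add atoms: dimethyldioxirane, CC1(C)OO1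
Why: Proposed new method: dioxirane oxidation of the diazoketone (known) gives the 1,2-dicarbonyl, which chelates divalent copper and undergoes an intramolecular carbonyl-ene reaction through a chair-like transition state with the forming C–O bond and C-7 both equatorial and the new C–C bond anti to the epoxide methyl (ligand chosen as the matched one), giving the 3S,4S trans product, while the six-membered hydrogen transfer takes H from the CH2 trans to the tether and leaves the E-trisubstituted side-chain olefin; the closest known reactions are the copper–bis(oxazoline) glyoxylate-ene reaction and the Lewis-acid cyclisation of citronellal to isopulegol.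

Step 9
Reactants: 14 (1S,3S,4S,6S)-3-hydroxy-1-methyl-4-[(2E)-6-methylhepta-2,5-dien-2-yl]-7-oxabicyclo[4.1.0]heptan-2-one
Product: 15 (1S,3S,4S,6S)-1-methyl-4-[(2E)-6-methylhepta-2,5-dien-2-yl]-2-oxo-7-oxabicyclo[4.1.0]heptan-3-yl 3-methylbutanoate
Conditions: (i-PrCH2CO)2O, DMAP (cat.), pyridine, CH2Cl2, 0 °C
Reagents that add atoms: 3-methylbutanoic anhydride, CC(C)CC(=O)OC(=O)CC(C)C
Why: DMAP-catalysed acylation of the secondary α-ketol hydroxyl; no stereocentre is touched.

Step 10
Reactants: 15 (1S,3S,4S,6S)-1-methyl-4-[(2E)-6-methylhepta-2,5-dien-2-yl]-2-oxo-7-oxabicyclo[4.1.0]heptan-3-yl 3-methylbutanoate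
Product: 17 (1S,3S,4S,6S)-4-[(4E)-6-hydroperoxy-6-methyl-3-oxohepta-1,4-dien-2-yl]-1-methyl-2-oxo-7-oxabicyclo[4.1.0]heptan-3-yl 3-methylbutanoate, via bis-hydroperoxide 16 (not isolated)
Conditions: O2, tetraphenylporphyrin (cat.), visible light, CH2Cl2, 0 °C; then Et3N (0.3 equiv), 0 °C
Reagents that add atoms: dioxygen, O=O
Why: two Schenck ene reactions of singlet oxygen (H from the vinylic methyl at the inner olefin, H from the doubly allylic CH2 at the terminal olefin, which gives the E olefin) are followed by Kornblum–DeLaMare dehydration, which only the secondary, doubly allylic hydroperoxide can undergo; regioisomeric ene products are expected and limit the yield, and no ring stereocentre is touched.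

## Compound list

1 | 5-bromo-2-methylpent-2-ene | CC(C)=CCCBr | starting material
2 | 6-methylhept-5-en-1-yne | C#CCCC=C(C)C | intermediate
3 | 3-methylfuran-2(5H)-one | CC1=CCOC1=O | starting material
4 | methyl (2Z)-4-bromo-2-methylbut-2-enoate | COC(=O)/C(C)=C\CBr | intermediate
5 | [(1E)-2,6-dimethylhepta-1,5-dien-1-yl]dimethylalumane | C[Al](C)/C=C(\C)CCC=C(C)C | intermediate
6 | methyl (2Z,5E)-2,6,10-trimethylundeca-2,5,9-trienoate | COC(=O)/C(C)=C\C/C=C(\C)CCC=C(C)C | intermediate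
7 | (2Z,5E)-2,6,10-trimethylundeca-2,5,9-trien-1-ol | OC/C(C)=C\C/C=C(\C)CCC=C(C)C | intermediate
8 | [(2R,3S)-3-[(2E)-3,7-dimethylocta-2,6-dien-1-yl]-2-methyloxiran-2-yl]methanol | CC(C)=CCC/C(C)=C/C[C@@H]1O[C@]1(C)CO | intermediate
9 | (2S,3S)-3-[(2E)-3,7-dimethylocta-2,6-dien-1-yl]-2-methyloxirane-2-carbaldehyde | CC(C)=CCC/C(C)=C/C[C@@H]1O[C@]1(C)C=O | intermediate
10 | (2S,3S)-3-[(2E)-3,7-dimethylocta-2,6-dien-1-yl]-2-methyloxirane-2-carboxylic acid | CC(C)=CCC/C(C)=C/C[C@@H]1O[C@]1(C)C(=O)O | intermediate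
11 | (2S,3S)-3-[(2E)-3,7-dimethylocta-2,6-dien-1-yl]-2-methyloxirane-2-carboxylic 2-methylpropyl carbonic anhydride | CC(C)=CCC/C(C)=C/C[C@@H]1O[C@]1(C)C(=O)OC(=O)OCC(C)C | intermediate
12 | 2-diazo-1-[(2S,3S)-3-[(2E)-3,7-dimethylocta-2,6-dien-1-yl]-2-methyloxiran-2-yl]ethan-1-one | CC(C)=CCC/C(C)=C/C[C@@H]1O[C@]1(C)C(=O)C=[N+]=[N-] | intermediate
13 | 2-[(2S,3S)-3-[(2E)-3,7-dimethylocta-2,6-dien-1-yl]-2-methyloxiran-2-yl]-2-oxoacetaldehyde | CC(C)=CCC/C(C)=C/C[C@@H]1O[C@]1(C)C(=O)C=O | intermediate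
14 | (1S,3S,4S,6S)-3-hydroxy-1-methyl-4-[(2E)-6-methylhepta-2,5-dien-2-yl]-7-oxabicyclo[4.1.0]heptan-2-one | CC(C)=CC/C=C(\C)[C@@H]1C[C@@H]2O[C@]2(C)C(=O)[C@H]1O | intermediate
15 | (1S,3S,4S,6S)-1-methyl-4-[(2E)-6-methylhepta-2,5-dien-2-yl]-2-oxo-7-oxabicyclo[4.1.0]heptan-3-yl 3-methylbutanoate | CC(C)=CC/C=C(\C)[C@@H]1C[C@@H]2O[C@]2(C)C(=O)[C@H]1OC(=O)CC(C)C | intermediate
16 | (1S,3S,4S,6S)-4-[(4E)-3,6-dihydroperoxy-6-methylhepta-1,4-dien-2-yl]-1-methyl-2-oxo-7-oxabicyclo[4.1.0]heptan-3-yl 3-methylbutanoate (both epimers at the CH–OOH carbon) | C=C(C(OO)/C=C/C(C)(C)OO)[C@@H]1C[C@@H]2O[C@]2(C)C(=O)[C@H]1OC(=O)CC(C)C | intermediate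
17 | (1S,3S,4S,6S)-4-[(4E)-6-hydroperoxy-6-methyl-3-oxohepta-1,4-dien-2-yl]-1-methyl-2-oxo-7-oxabicyclo[4.1.0]heptan-3-yl 3-methylbutanoate | C=C(C(=O)/C=C/C(C)(C)OO)[C@@H]1C[C@@H]2O[C@]2(C)C(=O)[C@H]1OC(=O)CC(C)C | target

## Step count and risks

Total: 10 steps. Longest linear sequence: 9 steps (1 → 2 → 6 → 7 → 8 → 10 → 12 → 14 → 15 → 17; the branch 3 → 4 joins at step 3).

The three steps most likely to fail:

**Step 8 (ring closure).** The closure depends on the epoxide surviving the Lewis acid, on the epoxide and catalyst together giving the right diastereomer, and on the hydrogen coming from C-8 and not from the methyl. The fallback sets out from 6 and closes the ring before the epoxide exists. Ester 6 is saponified (LiOH, THF–H2O) to (2Z,5E)-2,6,10-trimethylundeca-2,5,9-trienoic acid F1. This is taken through (2Z,5E)-2,6,10-trimethylundeca-2,5,9-trienoic 2-methylpropyl carbonic anhydride F2 and diazomethane to (3Z,6E)-1-diazo-3,7,11-trimethyldodeca-3,6,10-trien-2-one F3. Dimethyldioxirane gives (3Z,6E)-3,7,11-trimethyl-2-oxododeca-3,6,10-trienal F4. The same copper catalyst, now under catalyst control alone, cyclises it to (5S,6S)-6-hydroxy-2-methyl-5-[(2E)-6-methylhepta-2,5-dien-2-yl]cyclohex-2-en-1-one F5. Acylation with 3-methylbutanoic anhydride gives (1S,6S)-3-methyl-6-[(2E)-6-methylhepta-2,5-dien-2-yl]-2-oxocyclohex-3-en-1-yl 3-methylbutanoate F6. Luche reduction (NaBH4, CeCl3·7H2O, MeOH, −78 °C; axial hydride, equatorial alcohol cis to the side chain, as for carvone → cis-carveol) gives (1S,2S,6S)-2-hydroxy-3-methyl-6-[(2E)-6-methylhepta-2,5-dien-2-yl]cyclohex-3-en-1-yl 3-methylbutanoate F7. Hydroxyl-directed epoxidation (VO(acac)2, t-BuOOH) gives (1R,2R,3S,4S,6S)-2-hydroxy-1-methyl-4-[(2E)-6-methylhepta-2,5-dien-2-yl]-7-oxabicyclo[4.1.0]heptan-3-yl 3-methylbutanoate F8. Dess–Martin oxidation then rejoins the route at 15.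

**Step 10 (double ene and selective dehydration).** Each ene reaction has a competing regiochemistry, so perhaps a quarter to a third of the material is expected to reach 17, and the base must dehydrate the secondary hydroperoxide without harming the tertiary one or the methylene ketone. The fallback sets out from 15 and ends at 17. Photooxygenation to 16 is followed in the same flask by PPh3, giving (1S,3S,4S,6S)-4-[(4E)-3,6-dihydroxy-6-methylhepta-1,4-dien-2-yl]-1-methyl-2-oxo-7-oxabicyclo[4.1.0]heptan-3-yl 3-methylbutanoate F9. MnO2 oxidises only the doubly allylic secondary alcohol to (1S,3S,4S,6S)-4-[(4E)-6-hydroxy-6-methyl-3-oxohepta-1,4-dien-2-yl]-1-methyl-2-oxo-7-oxabicyclo[4.1.0]heptan-3-yl 3-methylbutanoate F10, and the regioisomers are separated at this stable stage. The hydroperoxide is installed last by acid-catalysed exchange of the tertiary allylic hydroxyl (50% H2O2, cat. H2SO4, Et2O, 0 °C), giving 17; this exchange is itself uncertain because the cation sits next to an electron-poor olefin.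

**Step 3 (Z-bromo ester and coupling).** Bromo ester 4 can relactonise or isomerise, and the coupling must keep the Z geometry and tolerate the ester. The fallback sets out from 2, rejoins at 6 and makes the Z olefin by olefination. Alkyne 2 is carboaluminated to 5 as before, converted to the ate complex with n-BuLi and opened with ethylene oxide to (3E)-4,8-dimethylnona-3,7-dien-1-ol F11. Dess–Martin oxidation gives (3E)-4,8-dimethylnona-3,7-dienal F12. Still–Gennari olefination with methyl 2-[bis(2,2,2-trifluoroethoxy)phosphoryl]propanoate (KN(SiMe3)2, 18-crown-6, THF, −78 °C) then gives 6.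

## Further compounds

F1 | step 8 | (2Z,5E)-2,6,10-trimethylundeca-2,5,9-trienoic acid | OC(=O)/C(C)=C\C/C=C(\C)CCC=C(C)C
F2 | step 8 | (2Z,5E)-2,6,10-trimethylundeca-2,5,9-trienoic 2-methylpropyl carbonic anhydride | CC(C)COC(=O)OC(=O)/C(C)=C\C/C=C(\C)CCC=C(C)C
F3 | step 8 | (3Z,6E)-1-diazo-3,7,11-trimethyldodeca-3,6,10-trien-2-one | [N-]=[N+]=CC(=O)/C(C)=C\C/C=C(\C)CCC=C(C)C
F4 | step 8 | (3Z,6E)-3,7,11-trimethyl-2-oxododeca-3,6,10-trienal | O=CC(=O)/C(C)=C\C/C=C(\C)CCC=C(C)C
F5 | step 8 | (5S,6S)-6-hydroxy-2-methyl-5-[(2E)-6-methylhepta-2,5-dien-2-yl]cyclohex-2-en-1-one | CC(C)=CC/C=C(\C)[C@@H]1CC=C(C)C(=O)[C@H]1O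
F6 | step 8 | (1S,6S)-3-methyl-6-[(2E)-6-methylhepta-2,5-dien-2-yl]-2-oxocyclohex-3-en-1-yl 3-methylbutanoate | CC(C)=CC/C=C(\C)[C@@H]1CC=C(C)C(=O)[C@H]1OC(=O)CC(C)C
F7 | step 8 | (1S,2S,6S)-2-hydroxy-3-methyl-6-[(2E)-6-methylhepta-2,5-dien-2-yl]cyclohex-3-en-1-yl 3-methylbutanoate | CC(C)=CC/C=C(\C)[C@@H]1CC=C(C)[C@H](O)[C@H]1OC(=O)CC(C)C
F8 | step 8 | (1R,2R,3S,4S,6S)-2-hydroxy-1-methyl-4-[(2E)-6-methylhepta-2,5-dien-2-yl]-7-oxabicyclo[4.1.0]heptan-3-yl 3-methylbutanoate | CC(C)=CC/C=C(\C)[C@@H]1C[C@@H]2O[C@]2(C)[C@H](O)[C@H]1OC(=O)CC(C)C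
F9 | step 10 | (1S,3S,4S,6S)-4-[(4E)-3,6-dihydroxy-6-methylhepta-1,4-dien-2-yl]-1-methyl-2-oxo-7-oxabicyclo[4.1.0]heptan-3-yl 3-methylbutanoate | C=C(C(O)/C=C/C(C)(C)O)[C@@H]1C[C@@H]2O[C@]2(C)C(=O)[C@H]1OC(=O)CC(C)C
F10 | step 10 | (1S,3S,4S,6S)-4-[(4E)-6-hydroxy-6-methyl-3-oxohepta-1,4-dien-2-yl]-1-methyl-2-oxo-7-oxabicyclo[4.1.0]heptan-3-yl 3-methylbutanoate | C=C(C(=O)/C=C/C(C)(C)O)[C@@H]1C[C@@H]2O[C@]2(C)C(=O)[C@H]1OC(=O)CC(C)C
F11 | step 3 | (3E)-4,8-dimethylnona-3,7-dien-1-ol | OCC/C=C(\C)CCC=C(C)C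
F12 | step 3 | (3E)-4,8-dimethylnona-3,7-dienal | O=CC/C=C(\C)CCC=C(C)C
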